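**Retrosynthetic overview**
1. Numbering: ring C1 (CH carrying the chain), C2=C3, C4 (C(OH)CH3), C5, C6; chain = heptenoate C1–C7. Late stage: chain C3–C4 by Nozaki–Hiyama–Kishi union of aldehyde 20 with iodoacrylate 25, chain C6 methyl by Cu-catalysed asymmetric conjugate addition, then acetylation and Si–O cleavage.
2. Ring C2=C3 is unveiled by dehydration of a secondary C3–OH next to the C4 carbinol. This trans-3,4-diol is stored as a bridged γ-lactone (6-oxabicyclo[3.2.1]octan-7-one, a temporary ring) whose carbonyl is chain C6 and which fixes ring C1 relative to C4; the surplus carboxyl at ring C1 is excised at the bridgehead.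
3. Key disconnection: ring C1–C2 and ring C3–C4, formed together when a vinylsulfonium C2 unit is inserted between the malonate carbon (ring C1) and the ketone carbon (ring C4) of acyclic dimethyl 2-(3-oxobutyl)malonate 3; the C3–C4 oxirane closes in the same operation.
4. Feature that allows it: in the six-membered ring the C2=C3 alkene lies between the methine C1 and the oxygenated quaternary C4 (a 1,4-pair). C2=C3–C4(OH) is the retron of a C3–C4 oxirane, so C2/C3 can come from one two-carbon acceptor/ylide unit placed between a carbon nucleophile (C1) and a carbonyl carbon (C4).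
5. Order of ring formation: cyclohexane and oxirane together (step 3), γ-lactone by oxirane opening (step 4), lactone opened (step 6), cyclohexene by dehydration (step 12).

Key step: step 3

Assumption: (2R,5R)-2,5-dimethylthiolane 4 is treated as a purchasable C2-symmetric sulfide (otherwise two steps from (2S,5S)-hexane-2,5-diol via the dimesylate and Na2S).

Step 1
Reactants: 1 dimethyl malonate; 2 but-3-en-2-one (methyl vinyl ketone)
Product: 3 dimethyl 2-(3-oxobutyl)malonate
Conditions: 1 (2 equiv), NaOMe (5 mol %), MeOH, 0 °C to rt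
Reagents that add atoms: none
Why: Michael addition of the malonate anion to the enone should give the mono-adduct when the malonate is in excess, and no stereocentre is formed.

Step 2
Reactants: 4 (2R,5R)-2,5-dimethylthiolane; 5 2-bromoethyl trifluoromethanesulfonate
Product: 7 (2R,5R)-1-ethenyl-2,5-dimethylthiolan-1-ium trifluoromethanesulfonate, via bromoethylsulfonium triflate 6 (not isolated)
Conditions: toluene, rt; then KHCO3, THF/H2O, rt
Reagents that add atoms: none
Why: S-alkylation of the sulfide by the primary triflate followed by base-induced loss of HBr is the standard entry to vinylsulfonium salts, and the C2 axis of the thiolane keeps sulfur non-stereogenic so that a single salt results with both ring stereocentres untouched.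

Step 3
Reactants: 3 dimethyl 2-(3-oxobutyl)malonate; 7 (2R,5R)-1-ethenyl-2,5-dimethylthiolan-1-ium trifluoromethanesulfonate
Product: 9 dimethyl (1R,6S)-1-methyl-7-oxabicyclo[4.1.0]heptane-4,4-dicarboxylate, via sulfonium ylide 8 (not isolated)
Conditions: DBU (1.2 equiv), CH2Cl2, 0 °C to rt
Reagents that add atoms: none
Why: Proposed new method: DBU deprotonates only the malonate C–H of 3, the anion adds to the vinylsulfonium salt 7 (Michael addition) to give ylide 8, the ylide carbon adds to the tethered methyl ketone, and the anti betaine expels the thiolane, so that ring C1–C2, ring C3–C4 and the C3–O–C4 oxirane of the target arise in one operation. The closest known reaction type is the vinylsulfonium epoxy-annulation of ketones and aldehydes that carry a tethered nitrogen or oxygen nucleophile; the new elements are the carbon (malonate) nucleophile, which makes a carbocycle, and the enantiopure dialkylsulfonium salt. The cyclohexane closes by 6-exo-trig attack of the ylide carbon on the carbonyl group and the oxirane by 3-exo-tet displacement of the sulfide. The two new stereocentres (C1 and C6 of 9) must be cis because the oxirane is fused to the six-membered ring, and their absolute sense is set in the ylide-to-ketone addition by the C2-symmetric thiolanium group on the ylide carbon (reagent control; the sense of induction has to be confirmed in the first run, the enantiomeric salt being equally accessible). The step needs C-alkylation of the malonate without ketone enolisation, secured by the acidity gap between the malonate C–H and the ketone α-C–H, and ring closure faster than proton transfer to the ylide, secured by the six-membered transition state; diastereoselectivity is not an issue because the malonate carbon is not stereogenic.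

Step 4
Reactants: 9 dimethyl (1R,6S)-1-methyl-7-oxabicyclo[4.1.0]heptane-4,4-dicarboxylate
Product: 11 (1R,4R,5R)-4-hydroxy-4-methyl-7-oxo-6-oxabicyclo[3.2.1]octane-1-carboxylic acid, via dilithium epoxy-dicarboxylate 10 (not isolated)
Conditions: LiOH (3 equiv), THF/MeOH/H2O, rt; then aq. HCl to pH 3, rt to 40 °C
Reagents that add atoms: lithium hydroxide, [Li+].[OH-]
Why: Saponification followed by intramolecular oxirane opening (5-exo-tet lactonisation) should work because only the carboxyl group trans to the oxirane oxygen can reach the secondary oxirane carbon from the rear, so this group becomes the γ-lactone carbonyl (the future chain C6, trans to the tertiary OH) with inversion at the attacked carbon, the tertiary C–O centre stays untouched and ring C1 becomes stereogenic through this differentiation of its two carboxyl groups.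

Step 5
Reactants: 11 (1R,4R,5R)-4-hydroxy-4-methyl-7-oxo-6-oxabicyclo[3.2.1]octane-1-carboxylic acid
Product: 12 (1R,4R,5R)-4-hydroxy-4-methyl-6-oxabicyclo[3.2.1]octan-7-one
Conditions: 9-mesityl-10-phenylacridinium tetrafluoroborate (5 mol %), PhSSPh (10 mol %), i-Pr2NEt (20 mol %), CF3CH2OH, 450 nm LEDs, rt
Reagents that add atoms: none
Why: Photoredox hydrodecarboxylation (carboxylate oxidation, loss of CO2, hydrogen-atom transfer from thiophenol) should excise the free carboxyl group, and because the radical sits at the bridgehead of the bicyclic lactone the new C–H bond can only form with retention, which places this hydrogen cis to the tertiary OH.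

Step 6
Reactants: 12 (1R,4R,5R)-4-hydroxy-4-methyl-6-oxabicyclo[3.2.1]octan-7-one
Product: 13 (1R,3R,4R)-3,4-dihydroxy-N-methoxy-N,4-dimethylcyclohexane-1-carboxamide
Conditions: MeNH(OMe)·HCl, i-PrMgCl, THF, −20 to 0 °C
Reagents that add atoms: N,O-dimethylhydroxylamine hydrochloride, CNOC.Cl
Why: Aminolysis of the lactone by the magnesium amide (Weinreb amide formation) should open the temporary ring without touching any of the three stereocentres.

Step 7
Reactants: 13 (1R,3R,4R)-3,4-dihydroxy-N-methoxy-N,4-dimethylcyclohexane-1-carboxamide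
Product: 14 (1R,3R,4R)-N-methoxy-N,4-dimethyl-3,4-bis(triethylsilyloxy)cyclohexane-1-carboxamide
Conditions: Et3SiOTf (2.5 equiv), 2,6-lutidine, CH2Cl2, −78 to 0 °C
Reagents that add atoms: triethylsilyl trifluoromethanesulfonate, CC[Si](CC)(CC)OS(=O)(=O)C(F)(F)F
Why: O-silylation with the silyl triflate covers the tertiary as well as the secondary hydroxyl and so blocks re-lactonisation and a later oxa-Michael addition.

Step 8
Reactants: 14 (1R,3R,4R)-N-methoxy-N,4-dimethyl-3,4-bis(triethylsilyloxy)cyclohexane-1-carboxamide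
Product: 15 (1R,3R,4R)-4-methyl-3,4-bis(triethylsilyloxy)cyclohexane-1-carbaldehyde
Conditions: i-Bu2AlH, THF, −78 °C; aqueous potassium sodium tartrate work-up
Reagents that add atoms: none
Why: Hydride reduction of the Weinreb amide stops at the chelated hemiaminal and releases the aldehyde only on work-up, and the low temperature keeps the α-stereocentre intact.

Step 9
Reactants: 15 (1R,3R,4R)-4-methyl-3,4-bis(triethylsilyloxy)cyclohexane-1-carbaldehyde
Product: 16 ethyl (2E)-3-[(1R,3R,4R)-4-methyl-3,4-bis(triethylsilyloxy)cyclohexyl]prop-2-enoate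
Conditions: (EtO)2P(O)CH2CO2Et, LiCl, DBU, MeCN, 0 °C to rt
Reagents that add atoms: triethyl phosphonoacetate, CCOC(=O)CP(=O)(OCC)OCC
Why: Horner–Wadsworth–Emmons olefination under mild LiCl/amine conditions should give the (E)-enoate without epimerising the α-branched aldehyde.

Step 10
Reactants: 16 ethyl (2E)-3-[(1R,3R,4R)-4-methyl-3,4-bis(triethylsilyloxy)cyclohexyl]prop-2-enoate
Product: 17 ethyl (3R)-3-[(1R,3R,4R)-4-methyl-3,4-bis(triethylsilyloxy)cyclohexyl]butanoate
Conditions: MeMgBr, copper iodide (CuI, 3 mol %), (S)-2,2'-bis(di-p-tolylphosphino)-1,1'-binaphthyl (4.5 mol %), t-BuOMe, −20 °C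
Reagents that add atoms: methylmagnesium bromide, C[Mg]Br
Why: Copper-catalysed asymmetric conjugate addition of the methyl Grignard reagent to the (E)-enoate sets the chain methyl stereocentre under ligand control (the ligand enantiomer is chosen to give 3R), which should override the weak bias of the neighbouring ring stereocentre.

Step 11
Reactants: 17 ethyl (3R)-3-[(1R,3R,4R)-4-methyl-3,4-bis(triethylsilyloxy)cyclohexyl]butanoate
Product: 18 ethyl (3R)-3-[(1R,3R,4R)-3-hydroxy-4-methyl-4-(triethylsilyloxy)cyclohexyl]butanoate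
Conditions: pyridinium p-toluenesulfonate (cat.), MeOH/CH2Cl2, 0 °C
Reagents that add atoms: none
Why: Acid-catalysed methanolysis (selective desilylation) should cleave the less hindered secondary silyl ether well before the tertiary one.

Step 12
Reactants: 18 ethyl (3R)-3-[(1R,3R,4R)-3-hydroxy-4-methyl-4-(triethylsilyloxy)cyclohexyl]butanoate
Product: 19 ethyl (3R)-3-[(1S,4R)-4-methyl-4-(triethylsilyloxy)cyclohex-2-en-1-yl]butanoate
Conditions: Burgess reagent (methyl N-(triethylammoniosulfonyl)carbamate), toluene, 60 °C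
Reagents that add atoms: none
Why: Syn-elimination of the secondary sulfamate (Burgess dehydration) can only take a hydrogen from the ring CH2 because the other neighbour is the fully substituted carbinol carbon, which places the alkene at ring C2=C3 and leaves ring C1 and C4 untouched.

Step 13
Reactants: 19 ethyl (3R)-3-[(1S,4R)-4-methyl-4-(triethylsilyloxy)cyclohex-2-en-1-yl]butanoate
Product: 20 (3R)-3-[(1S,4R)-4-methyl-4-(triethylsilyloxy)cyclohex-2-en-1-yl]butanal
Conditions: i-Bu2AlH (1.05 equiv), CH2Cl2, −78 °C
Reagents that add atoms: none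
Why: Low-temperature partial reduction of the ethyl ester stops at the aluminium hemiacetal and should give the aldehyde on work-up.

Step 14
Reactants: 1 dimethyl malonate; 21 5-bromo-2-methylpent-2-ene
Product: 22 dimethyl 2-(4-methylpent-3-en-1-yl)malonate
Conditions: NaH (1 equiv), 1 (2 equiv), THF/DMF, 0 to 60 °C
Reagents that add atoms: none
Why: SN2 alkylation of sodium dimethyl malonate by the primary bromide (malonic ester alkylation) should give the mono-alkylated ester when the malonate is in excess.

Step 15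
Reactants: 22 dimethyl 2-(4-methylpent-3-en-1-yl)malonate
Product: 23 dimethyl 2-(diiodomethyl)-2-(4-methylpent-3-en-1-yl)malonate
Conditions: NaH, CHI3, Et2O, reflux
Reagents that add atoms: iodoform, IC(I)I
Why: C-alkylation of the substituted malonate anion by iodoform is the established entry to 2-(diiodomethyl)malonates, the precursors of (E)-3-iodo-2-alkylacrylic acids.

Step 16
Reactants: 23 dimethyl 2-(diiodomethyl)-2-(4-methylpent-3-en-1-yl)malonate
Product: 24 (2E)-3-iodo-2-(4-methylpent-3-en-1-yl)prop-2-enoic acid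
Conditions: KOH, EtOH/H2O, reflux; then aq. HCl
Reagents that add atoms: potassium hydroxide, [K+].[OH-]
Why: Saponification and decarboxylative anti-elimination of iodide in one pot should give the iodoacrylic acid as the (E)-isomer, in which iodine and the carboxyl group are trans.

Step 17
Reactants: 24 (2E)-3-iodo-2-(4-methylpent-3-en-1-yl)prop-2-enoic acid
Product: 25 methyl (2E)-3-iodo-2-(4-methylpent-3-en-1-yl)prop-2-enoate
Conditions: MeI, K2CO3, DMF, rt
Reagents that add atoms: iodomethane, CI
Why: SN2 O-methylation of the carboxylate leaves the alkenyl iodide and its geometry untouched.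

Step 18
Reactants: 20 (3R)-3-[(1S,4R)-4-methyl-4-(triethylsilyloxy)cyclohex-2-en-1-yl]butanal; 25 methyl (2E)-3-iodo-2-(4-methylpent-3-en-1-yl)prop-2-enoate
Product: 26 methyl (2E,4S,6R)-4-hydroxy-2-(4-methylpent-3-en-1-yl)-6-[(1S,4R)-4-methyl-4-(triethylsilyloxy)cyclohex-2-en-1-yl]hept-2-enoate
Conditions: CrCl2 (3 equiv), NiCl2 (2 mol %), N-[2-(4-isopropyl-4,5-dihydrooxazol-2-yl)-6-methylphenyl]methanesulfonamide (3.3 equiv), Et3N (3.3 equiv), THF, rt
Reagents that add atoms: none
Why: In this Nozaki–Hiyama–Kishi coupling the alkenylchromium species should form from the iodide with retention of the (E)-geometry and add to the aldehyde, the new carbinol stereocentre being set by the chiral sulfonamide–oxazoline ligand on chromium (ligand enantiomer chosen to give 4S) because the β-methyl stereocentre exerts little control.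

Step 19
Reactants: 26 methyl (2E,4S,6R)-4-hydroxy-2-(4-methylpent-3-en-1-yl)-6-[(1S,4R)-4-methyl-4-(triethylsilyloxy)cyclohex-2-en-1-yl]hept-2-enoate
Product: 27 methyl (2E,4S,6R)-4-acetoxy-2-(4-methylpent-3-en-1-yl)-6-[(1S,4R)-4-methyl-4-(triethylsilyloxy)cyclohex-2-en-1-yl]hept-2-enoate
Conditions: Ac2O, pyridine, DMAP (cat.), CH2Cl2, 0 °C
Reagents that add atoms: acetic anhydride, CC(=O)OC(C)=O
Why: Acylation should take place at the only free hydroxyl (secondary, allylic) because the tertiary oxygen is still silylated.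

Step 20
Reactants: 27 methyl (2E,4S,6R)-4-acetoxy-2-(4-methylpent-3-en-1-yl)-6-[(1S,4R)-4-methyl-4-(triethylsilyloxy)cyclohex-2-en-1-yl]hept-2-enoate
Product: 28 methyl (2E,4S,6R)-4-acetoxy-6-[(1S,4R)-4-hydroxy-4-methylcyclohex-2-en-1-yl]-2-(4-methylpent-3-en-1-yl)hept-2-enoate (CNP0360342.1)
Conditions: HF·pyridine, pyridine, THF, 0 °C to rt
Reagents that add atoms: none
Why: Buffered fluoride-mediated desilylation should free the tertiary allylic alcohol without ionising it and without touching the acetate or the enoate.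

**Compound list**
1 | dimethyl malonate | COC(=O)CC(=O)OC | starting material
2 | but-3-en-2-one (methyl vinyl ketone) | CC(=O)C=C | starting material
3 | dimethyl 2-(3-oxobutyl)malonate | COC(=O)C(CCC(C)=O)C(=O)OC | intermediate
4 | (2R,5R)-2,5-dimethylthiolane | C[C@@H]1CC[C@@H](C)S1 | starting material
5 | 2-bromoethyl trifluoromethanesulfonate | BrCCOS(=O)(=O)C(F)(F)F | starting material
6 | (2R,5R)-1-(2-bromoethyl)-2,5-dimethylthiolan-1-ium trifluoromethanesulfonate | C[C@@H]1CC[C@@H](C)[S+]1CCBr.[O-]S(=O)(=O)C(F)(F)F | intermediate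
7 | (2R,5R)-1-ethenyl-2,5-dimethylthiolan-1-ium trifluoromethanesulfonate | C[C@@H]1CC[C@@H](C)[S+]1C=C.[O-]S(=O)(=O)C(F)(F)F | intermediate
8 | sulfonium ylide, dimethyl 2-{2-[(2R,5R)-2,5-dimethylthiolan-1-ium-1-yl]-2-idoethyl}-2-(3-oxobutyl)malonate | COC(=O)C(CCC(C)=O)(C[CH-][S+]1[C@H](C)CC[C@H]1C)C(=O)OC | intermediate
9 | dimethyl (1R,6S)-1-methyl-7-oxabicyclo[4.1.0]heptane-4,4-dicarboxylate | COC(=O)C1(C(=O)OC)CC[C@@]2(C)O[C@H]2C1 | intermediate
10 | dilithium (1R,6S)-1-methyl-7-oxabicyclo[4.1.0]heptane-4,4-dicarboxylate | [Li+].[Li+].[O-]C(=O)C1(C([O-])=O)CC[C@@]2(C)O[C@H]2C1 | intermediate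
11 | (1R,4R,5R)-4-hydroxy-4-methyl-7-oxo-6-oxabicyclo[3.2.1]octane-1-carboxylic acid | OC(=O)[C@@]12CC[C@@](C)(O)[C@@H](C1)OC2=O | intermediate
12 | (1R,4R,5R)-4-hydroxy-4-methyl-6-oxabicyclo[3.2.1]octan-7-one | [C@@H]12CC[C@@](C)(O)[C@@H](C1)OC2=O | intermediate
13 | (1R,3R,4R)-3,4-dihydroxy-N-methoxy-N,4-dimethylcyclohexane-1-carboxamide | CON(C)C(=O)[C@@H]1CC[C@@](C)(O)[C@H](O)C1 | intermediate
14 | (1R,3R,4R)-N-methoxy-N,4-dimethyl-3,4-bis(triethylsilyloxy)cyclohexane-1-carboxamide | CON(C)C(=O)[C@@H]1CC[C@@](C)(O[Si](CC)(CC)CC)[C@H](O[Si](CC)(CC)CC)C1 | intermediate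
15 | (1R,3R,4R)-4-methyl-3,4-bis(triethylsilyloxy)cyclohexane-1-carbaldehyde | O=C[C@@H]1CC[C@@](C)(O[Si](CC)(CC)CC)[C@H](O[Si](CC)(CC)CC)C1 | intermediate
16 | ethyl (2E)-3-[(1R,3R,4R)-4-methyl-3,4-bis(triethylsilyloxy)cyclohexyl]prop-2-enoate | CCOC(=O)/C=C/[C@@H]1CC[C@@](C)(O[Si](CC)(CC)CC)[C@H](O[Si](CC)(CC)CC)C1 | intermediate
17 | ethyl (3R)-3-[(1R,3R,4R)-4-methyl-3,4-bis(triethylsilyloxy)cyclohexyl]butanoate | CCOC(=O)C[C@@H](C)[C@@H]1CC[C@@](C)(O[Si](CC)(CC)CC)[C@H](O[Si](CC)(CC)CC)C1 | intermediate
18 | ethyl (3R)-3-[(1R,3R,4R)-3-hydroxy-4-methyl-4-(triethylsilyloxy)cyclohexyl]butanoate | CCOC(=O)C[C@@H](C)[C@@H]1CC[C@@](C)(O[Si](CC)(CC)CC)[C@H](O)C1 | intermediate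
19 | ethyl (3R)-3-[(1S,4R)-4-methyl-4-(triethylsilyloxy)cyclohex-2-en-1-yl]butanoate | CCOC(=O)C[C@@H](C)[C@H]1C=C[C@](C)(O[Si](CC)(CC)CC)CC1 | intermediate
20 | (3R)-3-[(1S,4R)-4-methyl-4-(triethylsilyloxy)cyclohex-2-en-1-yl]butanal | O=CC[C@@H](C)[C@H]1C=C[C@](C)(O[Si](CC)(CC)CC)CC1 | intermediate
21 | 5-bromo-2-methylpent-2-ene | CC(C)=CCCBr | starting material
22 | dimethyl 2-(4-methylpent-3-en-1-yl)malonate | COC(=O)C(CCC=C(C)C)C(=O)OC | intermediate
23 | dimethyl 2-(diiodomethyl)-2-(4-methylpent-3-en-1-yl)malonate | COC(=O)C(CCC=C(C)C)(C(I)I)C(=O)OC | intermediate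
24 | (2E)-3-iodo-2-(4-methylpent-3-en-1-yl)prop-2-enoic acid | OC(=O)/C(CCC=C(C)C)=C/I | intermediate
25 | methyl (2E)-3-iodo-2-(4-methylpent-3-en-1-yl)prop-2-enoate | COC(=O)/C(CCC=C(C)C)=C/I | intermediate
26 | methyl (2E,4S,6R)-4-hydroxy-2-(4-methylpent-3-en-1-yl)-6-[(1S,4R)-4-methyl-4-(triethylsilyloxy)cyclohex-2-en-1-yl]hept-2-enoate | COC(=O)/C(=C/[C@H](C[C@@H](C)[C@H]1C=C[C@](C)(O[Si](CC)(CC)CC)CC1)O)CCC=C(C)C | intermediate
27 | methyl (2E,4S,6R)-4-acetoxy-2-(4-methylpent-3-en-1-yl)-6-[(1S,4R)-4-methyl-4-(triethylsilyloxy)cyclohex-2-en-1-yl]hept-2-enoate | COC(=O)/C(=C/[C@H](C[C@@H](C)[C@H]1C=C[C@](C)(O[Si](CC)(CC)CC)CC1)OC(C)=O)CCC=C(C)C | intermediate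
28 | methyl (2E,4S,6R)-4-acetoxy-6-[(1S,4R)-4-hydroxy-4-methylcyclohex-2-en-1-yl]-2-(4-methylpent-3-en-1-yl)hept-2-enoate | COC(=O)/C(=C/[C@H](C[C@@H](C)[C@H]1C=C[C@](C)(O)CC1)OC(C)=O)CCC=C(C)C | target

Total steps: 20. Longest linear sequence: 15 steps (steps 1, 3 to 13, 18 to 20).

**Steps most likely to fail**

Step 3 (Proposed new method). Proton transfer from the ketone α-position to the ylide may outrun ring closure and leave open-chain sulfonium adducts, or the enantiofacial discrimination in the ylide-to-ketone addition may be low. The fallback uses known chemistry and sets out from 3. A Michael–Wittig annulation with vinyltriphenylphosphonium bromide (NaH, THF, reflux) should give the achiral cyclohexene dimethyl 4-methylcyclohex-3-ene-1,1-dicarboxylate F1. A Shi epoxidation of its trisubstituted alkene (fructose-derived ketone catalyst, KHSO5, K2CO3, MeCN/dimethoxymethane/H2O, 0 °C; catalyst enantiomer chosen for the (1R,6S)-oxirane) then returns to the route at 9.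

Step 12. The secondary sulfamate next to the silyloxy-bearing quaternary carbon may ionise and undergo a 1,2-shift (ring contraction or methyl migration) instead of syn-elimination, or sulfamate formation at the hindered hydroxyl may be slow. The fallback sets out from 18. Oxidation with Dess–Martin periodinane should give ethyl (3R)-3-[(1R,4R)-4-methyl-3-oxo-4-(triethylsilyloxy)cyclohexyl]butanoate F2. Kinetic enolisation, which is only possible towards the ring CH2 (KN(SiMe3)2, PhNTf2, THF, −78 °C), should give the enol triflate ethyl (3R)-3-[(1S,4R)-4-methyl-4-(triethylsilyloxy)-3-(trifluoromethylsulfonyloxy)cyclohex-2-en-1-yl]butanoate F3. Reduction with Pd(OAc)2, PPh3, Bu3N and HCO2H in DMF at 60 °C returns to the route at 19.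

Step 18. Facial selectivity in the addition of the alkenylchromium reagent to the β-branched aldehyde may be insufficient. The fallback sets out from 20 and 25. Ligand-free coupling (CrCl2, NiCl2 cat., DMSO) should give 26 together with its carbinol epimer methyl (2E,4R,6R)-4-hydroxy-2-(4-methylpent-3-en-1-yl)-6-[(1S,4R)-4-methyl-4-(triethylsilyloxy)cyclohex-2-en-1-yl]hept-2-enoate F4. Oxidation of the mixture with Dess–Martin periodinane should give the enone methyl (2E,6R)-2-(4-methylpent-3-en-1-yl)-6-[(1S,4R)-4-methyl-4-(triethylsilyloxy)cyclohex-2-en-1-yl]-4-oxohept-2-enoate F5. A CBS reduction (B-methyl oxazaborolidine of the enantiomer that gives 4S, catecholborane, toluene, −78 °C) returns to the route at 26.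

Further compounds
F1 | step 3 | dimethyl 4-methylcyclohex-3-ene-1,1-dicarboxylate | COC(=O)C1(C(=O)OC)CCC(C)=CC1
F2 | step 12 | ethyl (3R)-3-[(1R,4R)-4-methyl-3-oxo-4-(triethylsilyloxy)cyclohexyl]butanoate | CCOC(=O)C[C@@H](C)[C@@H]1CC[C@@](C)(O[Si](CC)(CC)CC)C(=O)C1
F3 | step 12 | ethyl (3R)-3-[(1S,4R)-4-methyl-4-(triethylsilyloxy)-3-(trifluoromethylsulfonyloxy)cyclohex-2-en-1-yl]butanoate | CCOC(=O)C[C@@H](C)[C@H]1C=C(OS(=O)(=O)C(F)(F)F)[C@](C)(O[Si](CC)(CC)CC)CC1
F4 | step 18 | methyl (2E,4R,6R)-4-hydroxy-2-(4-methylpent-3-en-1-yl)-6-[(1S,4R)-4-methyl-4-(triethylsilyloxy)cyclohex-2-en-1-yl]hept-2-enoate | COC(=O)/C(=C/[C@@H](C[C@@H](C)[C@H]1C=C[C@](C)(O[Si](CC)(CC)CC)CC1)O)CCC=C(C)C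
F5 | step 18 | methyl (2E,6R)-2-(4-methylpent-3-en-1-yl)-6-[(1S,4R)-4-methyl-4-(triethylsilyloxy)cyclohex-2-en-1-yl]-4-oxohept-2-enoate | COC(=O)/C(=C/C(=O)C[C@@H](C)[C@H]1C=C[C@](C)(O[Si](CC)(CC)CC)CC1)CCC=C(C)C
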